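The target is cut at the C2–N enamide bond (copper amidation) and at C5′–C6′ of the lower trienamide (Stille coupling), which leaves the epoxyquinol ring (C1 ketone, C4 carbinol, C5/C6 oxirane). Everything rests on one feature: without the C2 nitrogen the six-membered carbocycle is a mirror-symmetric 4-hydroxy-4-alkynylcyclohexa-2,5-dienone whose C2=C3 and C5=C6 enone arms are enantiotopic. A catalytic, hydroxyl-directed nucleophilic epoxidation of one arm forms the C5–O and C6–O bonds, closes the oxirane and fixes C4, C5 and C6 in one operation. Its precursor is achiral 4-hydroxy-4-[(triisopropylsilyl)ethynyl]cyclohexa-2,5-dien-1-one, one step from benzoquinone monoketal; the silylalkyne later becomes the (E)-vinylstannane.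

Key step: step 2

Assumption (chemistry): the ring keeps the numbering C1 (ketone), C4 (carbinol), C5/C6 (oxirane, C6 next to C1) throughout; the cinchonidine-derived catalyst of step 2 is assumed to favour the arm that gives the (4R,5R,6S) epoxide, and its pseudo-enantiomer N-benzylcinchoninium chloride would replace it if the other arm is favoured.

Step 1
Reactants: 1 4,4-dimethoxycyclohexa-2,5-dien-1-one; 2 (triisopropylsilyl)acetylene
Product: 5 4-hydroxy-4-[(triisopropylsilyl)ethynyl]cyclohexa-2,5-dien-1-one, via lithium (triisopropylsilyl)acetylide 3 (not isolated), via 4,4-dimethoxy-1-[(triisopropylsilyl)ethynyl]cyclohexa-2,5-dien-1-ol 4 (not isolated)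
Conditions: 2, n-BuLi, THF, −78 °C; add 1, −78 °C; then 1 M aq. HCl, THF, 0 °C → rt
Reagents that add atoms: water, O (carbonyl oxygen of 5, from ketal hydrolysis)
Why: 1,2-addition of a lithium acetylide to the quinone monoketal carbonyl followed by mild acid hydrolysis of the dimethyl ketal is the standard p-quinol synthesis, and no stereocentre arises because 5 keeps a mirror plane through C1 and C4.

Step 2
Reactants: 5 4-hydroxy-4-[(triisopropylsilyl)ethynyl]cyclohexa-2,5-dien-1-one
Product: 6 (4R,5R,6S)-5,6-epoxy-4-hydroxy-4-[(triisopropylsilyl)ethynyl]cyclohex-2-en-1-one (hydroxyl and oxirane oxygen on the same face)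
Conditions: t-BuOOH (1.05 equiv), N-benzylcinchonidinium chloride (10 mol %), aq. NaOH (0.2 equiv), toluene, 0 °C; quench with aq. Na2S2O3 when 5 is consumed
Reagents that add atoms: tert-butyl hydroperoxide, CC(C)(C)OO
Why: The chiral ammonium tert-butylperoxide ion pair, hydrogen-bonded to the C4 hydroxyl, adds in a conjugate sense to C5 of one enone arm of 5 on the hydroxyl face, and the C6 enolate then attacks the proximal peroxide oxygen and expels tert-butoxide. The closest known reaction type is the phase-transfer-catalysed asymmetric Weitz–Scheffer epoxidation of cyclic enones and of quinone monoketals, which are cyclohexa-2,5-dienones of the same class. The oxirane, the only ring formed, closes 3-exo-tet at oxygen, and its cis fusion to the six-membered ring is geometrically enforced. C5 and C6 are set relative to C4 by hydroxyl-directed delivery (oxirane syn to OH), while the absolute configuration of C4, C5 and C6 is decided together by the catalyst's choice between the enantiotopic C2=C3 and C5=C6 arms. The step needs facial selectivity, enantiotopic-arm selectivity and mono- over bis-epoxidation: the C4 hydroxyl of the substrate secures the face, the ion pair with the C9-hydroxy cinchona cation the arm, and limiting peroxide with substoichiometric base the mono-epoxide, helped by the faster drain of the minor enantiomer (which still carries the catalyst-preferred arm) to the meso bis-epoxide. The silylalkyne and the tertiary alcohol are inert to the nucleophilic peroxide.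

Step 3
Reactants: 6 (4R,5R,6S)-5,6-epoxy-4-hydroxy-4-[(triisopropylsilyl)ethynyl]cyclohex-2-en-1-one
Product: 7 (4R,5R,6S)-5,6-epoxy-4-hydroxy-2-iodo-4-[(triisopropylsilyl)ethynyl]cyclohex-2-en-1-one
Conditions: I2, pyridine/CH2Cl2 (1:1), 0 °C → rt, dark
Reagents that add atoms: iodine, II
Why: pyridine-mediated α-iodination of the enone (Baylis–Hillman-type conjugate addition at C3, iodination of the enolate at C2, loss of pyridine) is established for epoxycyclohexenones and touches none of the three stereocentres.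

Step 4
Reactants: 8 (E)-4-methylpent-2-enal; 9 triethyl (E)-4-phosphonobut-2-enoate (triethyl 4-phosphonocrotonate)
Product: 11 (2E,4E,6E)-8-methylnona-2,4,6-trienoic acid, via ethyl (2E,4E,6E)-8-methylnona-2,4,6-trienoate 10 (not isolated)
Conditions: LiOH·H2O, 4 Å MS, THF, reflux; then LiOH, THF/MeOH/H2O, rt; aq. HCl; recrystallisation
Reagents that add atoms: lithium hydroxide, [Li+].[OH-] (hydroxyl oxygen of the CO2H group)
Why: the vinylogous Horner–Wadsworth–Emmons olefination with the stabilised phosphonate should form the new C4=C5 bond E, and saponification in the same pot gives the acid, whose all-E isomer can be purified by crystallisation.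

Step 5
Reactants: 11 (2E,4E,6E)-8-methylnona-2,4,6-trienoic acid
Product: 13 (2E,4E,6E)-8-methylnona-2,4,6-trienamide, via isobutyl carbonic (2E,4E,6E)-8-methylnona-2,4,6-trienoic anhydride 12 (not isolated)
Conditions: i-BuOCOCl, N-methylmorpholine, THF, −15 °C; then NH3 (0.5 M in dioxane), −15 → 0 °C
Reagents that add atoms: ammonia, N
Why: mixed carbonic anhydride activation followed by ammonolysis at the acyl carbonyl is a standard primary amide synthesis that leaves the triene geometry untouched.

Step 6
Reactants: 7 (4R,5R,6S)-5,6-epoxy-4-hydroxy-2-iodo-4-[(triisopropylsilyl)ethynyl]cyclohex-2-en-1-one; 13 (2E,4E,6E)-8-methylnona-2,4,6-trienamide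
Product: 14 (2E,4E,6E)-N-{(4R,5R,6S)-5,6-epoxy-4-hydroxy-1-oxo-4-[(triisopropylsilyl)ethynyl]cyclohex-2-en-2-yl}-8-methylnona-2,4,6-trienamide
Conditions: CuI (10 mol %), N,N′-dimethylethylenediamine (20 mol %), Cs2CO3, THF, 50 °C, degassed, dark
Reagents that add atoms: none
Why: copper-catalysed Goldberg-type amidation of a vinyl iodide with a primary amide forms the C2–N bond at the activated α-iodoenone without involving C4–C6, and the silyl cap keeps the alkyne from forming a copper acetylide.

Step 7
Reactants: 14 (2E,4E,6E)-N-{(4R,5R,6S)-5,6-epoxy-4-hydroxy-1-oxo-4-[(triisopropylsilyl)ethynyl]cyclohex-2-en-2-yl}-8-methylnona-2,4,6-trienamide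
Product: 15 (2E,4E,6E)-N-[(4R,5R,6S)-5,6-epoxy-4-ethynyl-4-hydroxy-1-oxocyclohex-2-en-2-yl]-8-methylnona-2,4,6-trienamide
Conditions: TBAF/AcOH (1:1), THF, 0 °C → rt
Reagents that add atoms: none
Why: fluoride-induced protodesilylation of the alkynylsilane, buffered with acetic acid so that the epoxy ketone and the enamide are not exposed to basic fluoride.

Step 8
Reactants: 15 (2E,4E,6E)-N-[(4R,5R,6S)-5,6-epoxy-4-ethynyl-4-hydroxy-1-oxocyclohex-2-en-2-yl]-8-methylnona-2,4,6-trienamide
Product: 16 (2E,4E,6E)-N-{(4R,5R,6S)-5,6-epoxy-4-hydroxy-1-oxo-4-[(E)-2-(tributylstannyl)ethenyl]cyclohex-2-en-2-yl}-8-methylnona-2,4,6-trienamide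
Conditions: Bu3SnH (1.1 equiv, slow addition), PdCl2(PPh3)2 (3 mol %), THF, 0 °C
Reagents that add atoms: tributyltin hydride, CCCC[SnH](CCCC)CCCC
Why: palladium-catalysed syn-hydrostannation of a terminal alkyne places tin at the unhindered terminus when the propargylic carbon is fully substituted, which should give the (E)-β-stannane, and it is much faster than Pd–H reduction of the enone.

Step 9
Reactants: 17 cyclopentane-1,3-dione
Product: 18 2-(hydroxyimino)cyclopentane-1,3-dione
Conditions: NaNO2, aq. HCl, 0–5 °C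
Reagents that add atoms: sodium nitrite, [Na+].[O-]N=O
Why: C-nitrosation of the enolic 1,3-dione at C2 and tautomerisation to the oxime is the classical α-oximation of β-dicarbonyl compounds.

Step 10
Reactants: 18 2-(hydroxyimino)cyclopentane-1,3-dione
Product: 19 2-amino-3-hydroxycyclopent-2-en-1-one hydrochloride
Conditions: H2 (1 atm), 10% Pd/C, MeOH, HCl (1.1 equiv), rt
Reagents that add atoms: hydrogen chloride, Cl
Why: catalytic hydrogenation of the α-oximino dione gives the α-amino dione, which is trapped as the hydrochloride of its enol tautomer so that it cannot self-condense.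

Step 11
Reactants: 20 ethyl (E)-4-oxobut-2-enoate
Product: 21 ethyl (2E,4E)-5-iodopenta-2,4-dienoate
Conditions: CrCl2, CHI3, THF, 0 °C, dark
Reagents that add atoms: iodoform, IC(I)I
Why: Takai olefination of the aldehyde with the chromium carbenoid from iodoform should give the (E)-vinyl iodide, and the ester and the existing E alkene are not touched.

Step 12
Reactants: 21 ethyl (2E,4E)-5-iodopenta-2,4-dienoate
Product: 22 (2E,4E)-5-iodopenta-2,4-dienoic acid
Conditions: LiOH, THF/H2O, 0 °C → rt; aq. HCl; recrystallisation, dark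
Reagents that add atoms: lithium hydroxide, [Li+].[OH-] (hydroxyl oxygen of the CO2H group)
Why: ester saponification, to which the vinyl iodide is stable at room temperature, with crystallisation of the acid to remove any (4Z) isomer.

Step 13
Reactants: 22 (2E,4E)-5-iodopenta-2,4-dienoic acid; 19 2-amino-3-hydroxycyclopent-2-en-1-one hydrochloride
Product: 24 (2E,4E)-N-(2-hydroxy-5-oxocyclopent-1-en-1-yl)-5-iodopenta-2,4-dienamide, via (2E,4E)-5-iodopenta-2,4-dienoyl chloride 23 (not isolated)
Conditions: (COCl)2, DMF (cat.), CH2Cl2, 0 °C → rt, concentrate; then 19, Et3N, CH2Cl2/THF, 0 °C → rt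
Reagents that add atoms: none
Why: Schotten–Baumann-type N-acylation of the aminocyclopentenone with the acid chloride, in which any enol ester formed first should transfer its acyl group to nitrogen to give the hydrogen-bonded amide.

Step 14
Reactants: 16 (2E,4E,6E)-N-{(4R,5R,6S)-5,6-epoxy-4-hydroxy-1-oxo-4-[(E)-2-(tributylstannyl)ethenyl]cyclohex-2-en-2-yl}-8-methylnona-2,4,6-trienamide; 24 (2E,4E)-N-(2-hydroxy-5-oxocyclopent-1-en-1-yl)-5-iodopenta-2,4-dienamide
Product: 25 manumycin G, (2E,4E,6E)-N-[(4S,5R,6S)-5,6-epoxy-4-hydroxy-4-{(1E,3E,5E)-7-[(2-hydroxy-5-oxocyclopent-1-en-1-yl)amino]-7-oxohepta-1,3,5-trien-1-yl}-1-oxocyclohex-2-en-2-yl]-8-methylnona-2,4,6-trienamide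
Conditions: Pd2(dba)3 (5 mol %), AsPh3 (20 mol %), DMF, rt, dark
Reagents that add atoms: none
Why: Stille coupling of an (E)-vinylstannane with an (E,E)-dienyl iodide proceeds with retention at both sp2 carbons under neutral conditions at room temperature, so the free hydroxyl, epoxy ketone, enamide and acidic enol should be tolerated (the C4 descriptor changes from R to S only through CIP priorities).

Compound list
1 | 4,4-dimethoxycyclohexa-2,5-dien-1-one | COC1(OC)C=CC(=O)C=C1 | starting material
2 | (triisopropylsilyl)acetylene | C#C[Si](C(C)C)(C(C)C)C(C)C | starting material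
3 | lithium (triisopropylsilyl)acetylide | [Li]C#C[Si](C(C)C)(C(C)C)C(C)C | intermediate (not isolated)
4 | 4,4-dimethoxy-1-[(triisopropylsilyl)ethynyl]cyclohexa-2,5-dien-1-ol | COC1(OC)C=CC(O)(C#C[Si](C(C)C)(C(C)C)C(C)C)C=C1 | intermediate (not isolated)
5 | 4-hydroxy-4-[(triisopropylsilyl)ethynyl]cyclohexa-2,5-dien-1-one | O=C1C=CC(O)(C#C[Si](C(C)C)(C(C)C)C(C)C)C=C1 | intermediate
6 | (4R,5R,6S)-5,6-epoxy-4-hydroxy-4-[(triisopropylsilyl)ethynyl]cyclohex-2-en-1-one | C1=C[C@@](O)(C#C[Si](C(C)C)(C(C)C)C(C)C)[C@@H]2O[C@@H]2C1=O | intermediate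
7 | (4R,5R,6S)-5,6-epoxy-4-hydroxy-2-iodo-4-[(triisopropylsilyl)ethynyl]cyclohex-2-en-1-one | IC1=C[C@@](O)(C#C[Si](C(C)C)(C(C)C)C(C)C)[C@@H]2O[C@@H]2C1=O | intermediate
8 | (E)-4-methylpent-2-enal | CC(C)/C=C/C=O | starting material
9 | triethyl (E)-4-phosphonobut-2-enoate | CCOC(=O)/C=C/CP(=O)(OCC)OCC | starting material
10 | ethyl (2E,4E,6E)-8-methylnona-2,4,6-trienoate | CC(C)/C=C/C=C/C=C/C(=O)OCC | intermediate (not isolated)
11 | (2E,4E,6E)-8-methylnona-2,4,6-trienoic acid | CC(C)/C=C/C=C/C=C/C(=O)O | intermediate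
12 | isobutyl carbonic (2E,4E,6E)-8-methylnona-2,4,6-trienoic anhydride | CC(C)/C=C/C=C/C=C/C(=O)OC(=O)OCC(C)C | intermediate (not isolated)
13 | (2E,4E,6E)-8-methylnona-2,4,6-trienamide | CC(C)/C=C/C=C/C=C/C(N)=O | intermediate
14 | (2E,4E,6E)-N-{(4R,5R,6S)-5,6-epoxy-4-hydroxy-1-oxo-4-[(triisopropylsilyl)ethynyl]cyclohex-2-en-2-yl}-8-methylnona-2,4,6-trienamide | CC(C)/C=C/C=C/C=C/C(=O)NC1=C[C@@](O)(C#C[Si](C(C)C)(C(C)C)C(C)C)[C@@H]2O[C@@H]2C1=O | intermediate
15 | (2E,4E,6E)-N-[(4R,5R,6S)-5,6-epoxy-4-ethynyl-4-hydroxy-1-oxocyclohex-2-en-2-yl]-8-methylnona-2,4,6-trienamide | CC(C)/C=C/C=C/C=C/C(=O)NC1=C[C@@](O)(C#C)[C@@H]2O[C@@H]2C1=O | intermediate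
16 | (2E,4E,6E)-N-{(4R,5R,6S)-5,6-epoxy-4-hydroxy-1-oxo-4-[(E)-2-(tributylstannyl)ethenyl]cyclohex-2-en-2-yl}-8-methylnona-2,4,6-trienamide | CC(C)/C=C/C=C/C=C/C(=O)NC1=C[C@@](O)(/C=C/[Sn](CCCC)(CCCC)CCCC)[C@@H]2O[C@@H]2C1=O | intermediate
17 | cyclopentane-1,3-dione | O=C1CCC(=O)C1 | starting material
18 | 2-(hydroxyimino)cyclopentane-1,3-dione | O=C1CCC(=O)C1=NO | intermediate
19 | 2-amino-3-hydroxycyclopent-2-en-1-one hydrochloride | NC1=C(O)CCC1=O.Cl | intermediate
20 | ethyl (E)-4-oxobut-2-enoate | CCOC(=O)/C=C/C=O | starting material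
21 | ethyl (2E,4E)-5-iodopenta-2,4-dienoate | CCOC(=O)/C=C/C=C/I | intermediate
22 | (2E,4E)-5-iodopenta-2,4-dienoic acid | OC(=O)/C=C/C=C/I | intermediate
23 | (2E,4E)-5-iodopenta-2,4-dienoyl chloride | ClC(=O)/C=C/C=C/I | intermediate (not isolated)
24 | (2E,4E)-N-(2-hydroxy-5-oxocyclopent-1-en-1-yl)-5-iodopenta-2,4-dienamide | O=C(/C=C/C=C/I)NC1=C(O)CCC1=O | intermediate
25 | manumycin G | CC(C)/C=C/C=C/C=C/C(=O)NC1=C[C@@](O)(/C=C/C=C/C=C/C(=O)NC2=C(O)CCC2=O)[C@@H]2O[C@@H]2C1=O | target

Total step count: 14.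
Longest linear sequence: 7 steps (steps 1, 2, 3, 6, 7, 8 and 14, from 1).

Steps most likely to fail

Step 2. The catalyst may discriminate poorly between the two enantiotopic enone arms, and a second epoxidation or base-induced degradation of the quinol may compete. The fallback sets the oxirane first and C4 afterwards. It sets out from 1: a tartrate-mediated asymmetric nucleophilic epoxidation of the quinone monoketal (trityl hydroperoxide, NaHMDS, the diisopropyl tartrate antipode that gives the 2R,3S oxirane, toluene, −78 → −40 °C) should give (2R,3S)-2,3-epoxy-4,4-dimethoxycyclohex-5-en-1-one F1. Addition of lithium acetylide 3 (THF, −78 °C) to the carbonyl on the face anti to the oxirane oxygen should give (1R,2R,3S)-2,3-epoxy-4,4-dimethoxy-1-[(triisopropylsilyl)ethynyl]cyclohex-5-en-1-ol F2, with the hydroxyl syn to the oxirane. Ketal hydrolysis (aq. oxalic acid, THF, or montmorillonite K10, CH2Cl2) comes back to the route at 6.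

Step 6. C–N coupling of the polyene primary amide may be slow, so that protodeiodination, aza-Michael addition at C3 or base-induced degradation of the epoxy ketone win. The fallback separates C–N bond formation from amide formation. It sets out from 7: palladium-catalysed amination with benzophenone imine (Pd2(dba)3, Xantphos, Cs2CO3, toluene, 50 °C) should give (4R,5R,6S)-2-[(diphenylmethylidene)amino]-5,6-epoxy-4-hydroxy-4-[(triisopropylsilyl)ethynyl]cyclohex-2-en-1-one F3. Mild hydrolysis (aq. citric acid, THF, rt) should release (4R,5R,6S)-2-amino-5,6-epoxy-4-hydroxy-4-[(triisopropylsilyl)ethynyl]cyclohex-2-en-1-one F4. N-acylation with (2E,4E,6E)-8-methylnona-2,4,6-trienoyl chloride F5 (from 11 with oxalyl chloride and catalytic DMF), in pyridine/CH2Cl2 with catalytic DMAP at 0 °C, comes back to the route at 14.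

Step 8. Regio- and chemoselectivity may be lost: tin may be delivered to the internal alkyne carbon, Pd–H may reduce the 2-amidoenone or open the epoxy ketone, and the stannane may protodestannylate on purification. The fallback replaces tin by silicon and merges with the last coupling. It sets out from 15: platinum-catalysed hydrosilylation with benzyldimethylsilane (Pt(dvds), P(t-Bu)3, THF, rt) should give (2E,4E,6E)-N-{(4R,5R,6S)-4-[(E)-2-(benzyldimethylsilyl)ethenyl]-5,6-epoxy-4-hydroxy-1-oxocyclohex-2-en-2-yl}-8-methylnona-2,4,6-trienamide F6. Fluoride-promoted Hiyama–Denmark coupling of F6 with 24 (Pd2(dba)3, TBAF, THF, 0 °C → rt) comes back to the route at 25.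

Further compounds
F1 | step 2 | (2R,3S)-2,3-epoxy-4,4-dimethoxycyclohex-5-en-1-one | C1=CC(=O)[C@@H]2O[C@@H]2C1(OC)OC
F2 | step 2 | (1R,2R,3S)-2,3-epoxy-4,4-dimethoxy-1-[(triisopropylsilyl)ethynyl]cyclohex-5-en-1-ol | C1=C[C@@](O)(C#C[Si](C(C)C)(C(C)C)C(C)C)[C@@H]2O[C@@H]2C1(OC)OC
F3 | step 6 | (4R,5R,6S)-2-[(diphenylmethylidene)amino]-5,6-epoxy-4-hydroxy-4-[(triisopropylsilyl)ethynyl]cyclohex-2-en-1-one | N(=C(c3ccccc3)c3ccccc3)C1=C[C@@](O)(C#C[Si](C(C)C)(C(C)C)C(C)C)[C@@H]2O[C@@H]2C1=O
F4 | step 6 | (4R,5R,6S)-2-amino-5,6-epoxy-4-hydroxy-4-[(triisopropylsilyl)ethynyl]cyclohex-2-en-1-one | NC1=C[C@@](O)(C#C[Si](C(C)C)(C(C)C)C(C)C)[C@@H]2O[C@@H]2C1=O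
F5 | step 6 | (2E,4E,6E)-8-methylnona-2,4,6-trienoyl chloride | CC(C)/C=C/C=C/C=C/C(Cl)=O
F6 | step 8 | (2E,4E,6E)-N-{(4R,5R,6S)-4-[(E)-2-(benzyldimethylsilyl)ethenyl]-5,6-epoxy-4-hydroxy-1-oxocyclohex-2-en-2-yl}-8-methylnona-2,4,6-trienamide | CC(C)/C=C/C=C/C=C/C(=O)NC1=C[C@@](O)(/C=C/[Si](C)(C)Cc3ccccc3)[C@@H]2O[C@@H]2C1=O
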